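The pitfall in this flask is to watch the clock, when E.J.X forms while solid E and dissolved J.X stand together, so the time to reckon is how long the solid lasts.

E 1.0 M; X 1.05 M; time 30 min

- percentages count the E that a species holds: one E.J.X counts as two
- J.X is meant together with its G
- solid, in amounts per volume of the solution: E, G
- at the start none of E is in solution
- run time (flask): 30 min

    E ⇌ J, rate k1*(cs1 - [J]) while solid is left; crystals form when [J] > cs1 (cs1 = 43 mM, k1 = 0.14 /s)
    J + X → J.X (k2 = 0.88 /M/s)
    G ⇌ J.X, rate k3*(cs3 - [J.X]) while solid is left; crystals form when [J.X] > cs3 (cs3 = 0.48 M, k3 = 0.089 /s)
    E + J.X → E.J.X (k4 = 0.0033 /M/s)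

- J.X and G together at 30 min, in percent of the E charged
- the change that raises the amount of J.X and G together at 30 min, in percent of the E charged most ("none" if none brings more than 2 percentage points) (dusk / midnight / noon / summer / none)
- amount of J.X and G together at 30 min, in percent of the E charged, after dusk

- dusk: doubling the solubility in step 3, all else as stated
- midnight: doubling the dissolution coefficient of step 1, all else as stated
- noon: doubling the solubility in step 1, all else as stated
- summer: doubling the dissolution coefficient of step 3, all else as stated

Solid E starts by delivering J into an empty solution at r = 0.361 M/min, the dissolution coefficient times the solubility of J. J standing in solution slows this: at the charged X, X captures J at a frequency of 0.924 /s against a dissolution coefficient of 0.14 /s, so at the start dissolution is the rate-limiting step. The rate is then r times f, the capture frequency over the sum of both frequencies. That factor f is 0.868 at the charged X and, in my reckoning, which counts one X for each E, falls to 0.239 once X is down to its excess over E. Adding up this slowing over the X used gives T, the emptying time of the solid, as a full-rate term τ plus a lag λ: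

τ = 1.0 M / r = 2.77 min

λ = ln(1.05 M / (1.05 M − 1.0 M)) / (0.88 /M/s · 43 mM) = 1.34 min

T = τ + λ = 4.11 min

I let E fall and J.X climb to its solubility in straight lines over T, and count two E in each E.J.X, which gives the share lost:

L = 0.0033 /M/s · 0.48 M · T / 3 = 13.0%

So I commit to 87.0%. T under noon, 2.05 min, is shorter than under midnight, 2.73 min, so I choose noon; for dusk this reckoning gives me no number.

The forecast gives 81%, lower than my figure, with noon as the best change and 80% after dusk, holding that “each E.J.X costs two units of yield”.

The flask gives 83.3% of J.X and G together, and 16.7% stands in E.J.X against my L of 13.0%. After dusk J.X and G together stand at 82.5%, and the best change is noon, worth 7.4 percentage points. The flask still holds 7.81% of its E at 3.00 min, earlier than T. With 0.60 M of E, T becomes 2.03 min and L becomes 6.44%, and that neighbour flask ends with 6.92% in E.J.X. The flask itself is at rest by 15.0 min, with E at 0%, J at 0% and 12.7% of X unbound. Ten times the asked time changes nothing: at 300 min J.X and G together stand at 83.3%.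

All constants are made up; the run is a simulation.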